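**Retrosynthetic overview**

1. Target ⇒ aryl tri-O-methyl ether lacking the two formyl groups (thiolate demethylation; bromination, lithiation–DMF) ⇒ C10 methine from a C10 tertiary acetate (dehydration, face-selective hydrogenation) and C3 methylene from a C3 ketone (Barton–McCombie).
2. C4–C9′ bond (quaternary C4, C5=C6 alkene): α-attack of a guaia-3,5-dien-3-olate on the isobutyl o-quinone methide of a phloroglucinol dimethyl ether. The dienolate is made without base by reductive loss of a C6 acetoxy group. This activating group is added because deprotonation of the hydroazulenone would compete at H-1 and C2 and expel the C10 acetate, and because a silyl dienol ether would bond through C6.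
3. Key disconnection: 6,10-diacetoxyguaia-4,11-dien-3-one ⇒ 6-acetoxy-10-epi-1,2-dehydro-α-cyperone by dienone photorearrangement in acetic acid (C1–C5 made, C5–C10 broken, acetate on C10).
4. Feature the plan rests on: the guaiane core, a five-membered ring (C1–C5, methyl on C4) fused at C1/C5 to a seven-membered ring (C1, C5–C10) carrying a methyl on C10 and the C3 unit on C7, 1,4 across the ring. A eudesmane gives this skeleton when the ring-fusion bond moves from C5–C10 to C1–C5 (guaiane numbering throughout; C11 is the carbinol carbon, C9′ the benzylic carbon).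
5. Ring order: ring B of the eudesmane is the carvone ring; ring A is added by Robinson annulation; the photoreaction turns ring A into the five-membered ring and ring B into the seven-membered ring in one step; the aromatic ring is brought in intact.

Key step: step 7

Remark: the epimers drawn at C6 (8–12) and at C3 (23, 24) are the expected major ones; both centres are removed later (steps 10 and 16), so their ratio is of no consequence.

**Route**

Step 1
Reactants: 1 (R)-carvone
Product: 2 (2R,5R)-dihydrocarvone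
Conditions: Zn dust, KOH, EtOH–H2O, reflux
Reagents that add atoms: none
Why: Zinc/alkali conjugate reduction of the enone leaves the isolated isopropenyl group and the C5 stereocentre untouched; C2 forms as an epimer mixture that converges when C2 is enolised in step 2.

Step 2
Reactants: 2 (2R,5R)-dihydrocarvone; 3 ethyl vinyl ketone
Product: 6 10-epi-α-cyperone, via Michael adduct 4 (not isolated), via ketol 5 (not isolated)
Conditions: KOH, EtOH, 0 °C to rt; then KOH, EtOH, reflux
Reagents that add atoms: none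
Why: Robinson annulation: the more substituted enolate adds to 3 by axial bond formation, which places the new chain cis to the equatorial isopropenyl group and so the angular methyl trans to it, and aldol condensation–dehydration of 4 through 5 closes ring A as the enone.

Step 3
Reactants: 6 10-epi-α-cyperone
Product: 7 3-acetoxy-10-epi-eudesma-3,5,11-triene
Conditions: isopropenyl acetate, p-TsOH (cat.), reflux
Reagents that add atoms: isopropenyl acetate, CC(=C)OC(C)=O
Why: Acid-catalysed enol acetylation under equilibrating conditions gives the linearly conjugated 3,5-dienol acetate, C6 being the only γ-position because C10 is quaternary.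

Step 4
Reactants: 7 3-acetoxy-10-epi-eudesma-3,5,11-triene
Product: 8 6α-hydroxy-10-epi-α-cyperone
Conditions: m-CPBA (1.0 equiv), 95% EtOH, 0 °C
Reagents that add atoms: m-chloroperoxybenzoic acid, OOC(=O)c1cccc(Cl)c1
Why: Vinylogous Rubottom-type oxidation: the peracid epoxidises the electron-rich C5=C6 bond of the 1-acetoxydiene faster than the isolated 1,1-disubstituted alkene and the epoxide collapses with loss of the acetyl group to the γ-hydroxy enone, as in the 6-hydroxylation of steroid dienol acetates; axial attack cis to the C10 methyl is assumed for C6.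

Step 5
Reactants: 8 6α-hydroxy-10-epi-α-cyperone
Product: 9 6α-acetoxy-10-epi-α-cyperone
Conditions: Ac2O, pyridine, DMAP (cat.), CH2Cl2, rt
Reagents that add atoms: acetic anhydride, CC(=O)OC(C)=O
Why: DMAP-catalysed acetylation of the secondary allylic alcohol installs the leaving group used in step 10 and shields the alcohol from oxidation by DDQ.

Step 6
Reactants: 9 6α-acetoxy-10-epi-α-cyperone
Product: 10 6α-acetoxy-10-epi-1,2-dehydro-α-cyperone
Conditions: DDQ, dioxane, reflux
Reagents that add atoms: none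
Why: DDQ dehydrogenation of a 4-en-3-one under neutral conditions runs through the C2 enol and hydride loss from C1 to give the cross-conjugated 1,4-dien-3-one without touching C6, C7 or C10.

Step 7
Reactants: 10 6α-acetoxy-10-epi-1,2-dehydro-α-cyperone
Product: 12 6α,10β-diacetoxy-1βH-guaia-4,11-dien-3-one, via oxyallyl zwitterion 11 (not isolated)
Conditions: hν (medium-pressure Hg lamp, Pyrex filter), degassed glacial AcOH, rt, Ar
Reagents that add atoms: acetic acid, CC(=O)O
Why: n–π* excitation and 1,5-bonding (C1–C5) give the bicyclo[3.1.0]hexenone oxyallyl zwitterion 11; protonation on oxygen and acetolysis of its cyclopropane at C10 with cleavage of the C5–C10 bond give the cyclopentenone. The closest known reaction is the conversion of santonin, which also carries a C6 acyloxy group, into O-acetylisophotosantonic lactone in acetic acid. The five-membered ring closes by the C1–C5 bond across the dienone (3-exo closure to the cyclopropane within the excited chromophore); the seven-membered ring is not closed by a cyclisation but is ring B enlarged when the C5–C10 bond breaks. C1 is set by the C10 centre: ring B must stay cis-fused on the cyclopropane, so C10 swings to the face of its own methyl group and H-1 ends on the opposite (β) face, trans to that methyl; C10 is set by backside attack of acetic acid anti to the breaking C5–C10 bond (acetate β, cis to H-1). The step needs opening of the C5–C10 and not the C1–C10 cyclopropane bond, which the C4 methyl group secures by stabilising the cationic centre at C4 that this cleavage feeds.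

Step 8
Reactants: 13 2-hydroxy-4,6-dimethoxybenzaldehyde
Product: 14 tert-butyl 2-formyl-3,5-dimethoxyphenyl carbonate
Conditions: Boc2O, i-Pr2NEt, DMAP (cat.), THF, rt
Reagents that add atoms: di-tert-butyl dicarbonate, CC(C)(C)OC(=O)OC(=O)OC(C)(C)C
Why: DMAP-catalysed acylation of the phenol gives the aryl tert-butyl carbonate needed for the carbonate-transfer cascade of step 10.

Step 9
Reactants: 14 tert-butyl 2-formyl-3,5-dimethoxyphenyl carbonate; 15 isobutylmagnesium bromide
Product: 16 tert-butyl 2-(1-hydroxy-3-methylbutyl)-3,5-dimethoxyphenyl carbonate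
Conditions: THF, −78 °C; AcOH quench at −78 °C
Reagents that add atoms: none
Why: Grignard 1,2-addition to the aldehyde with a cold acidic quench should give the benzylic alcohol before the carbonate can migrate; the carbinol centre is racemic and is lost in step 10.

Step 10
Reactants: 12 6α,10β-diacetoxy-1βH-guaia-4,11-dien-3-one; 16 tert-butyl 2-(1-hydroxy-3-methylbutyl)-3,5-dimethoxyphenyl carbonate
Product: 19 10β-acetoxy-4β-[1-(2-hydroxy-4,6-dimethoxyphenyl)-3-methylbutyl]-1βH-guaia-5,11-dien-3-one, via diiodosamarium dienolate 17 (not isolated), via o-quinone methide 18 (not isolated)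
Conditions: 12, SmI2 (2.1 equiv), THF–DMPU, −78 °C; then 16 pre-treated with t-BuMgCl (1.0 equiv, THF, −78 °C) added by cannula; −78 to −20 °C; aq. NH4Cl
Reagents that add atoms: none
Why: Proposed new method: two-electron reduction of the γ-acetoxy enone by SmI2 expels the C6 acetate and gives only the C3–O, C5=C6 dienolate 17 with no base present, so H-1, C2 and the C10 acetate are not touched (closest known type: SmI2 reductive cleavage of γ-acyloxy enones and enoates with α-trapping of the dienolate); the magnesium alkoxide of 16 transfers its carbonate to the benzylic oxygen and loses tert-butyl carbonate to give the o-quinone methide 18 (closest known type: anionic o-quinone methide generation followed by enolate or Grignard 1,4-addition); metal dienolates react at the α-carbon, so 17 should add through C4 to the exocyclic carbon of 18 in a closed transition state with the metal bridging both oxygens, driven by aromatisation, which creates the quaternary C4 and leaves the C5=C6 alkene; C4 is attacked on its β face, anti to the C1–C10 bond, and with E-configured 18 held by the metal bridge its C9′–H lies over the five-membered ring and the isobutyl group points toward C6, which gives the C9′ configuration of the target.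

Step 11
Reactants: 19 10β-acetoxy-4β-[1-(2-hydroxy-4,6-dimethoxyphenyl)-3-methylbutyl]-1βH-guaia-5,11-dien-3-one
Product: 20 10β-acetoxy-4β-[3-methyl-1-(2,4,6-trimethoxyphenyl)butyl]-1βH-guaia-5,11-dien-3-one
Conditions: MeI, K2CO3, acetone, reflux
Reagents that add atoms: iodomethane, CI
Why: Williamson methylation of the phenoxide (the open form of the phenol-ketone/hemiketal pair) gives the symmetric trimethoxyaryl group; K2CO3 is too weak to enolise the ketone toward C2.

Step 12
Reactants: 20 10β-acetoxy-4β-[3-methyl-1-(2,4,6-trimethoxyphenyl)butyl]-1βH-guaia-5,11-dien-3-one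
Product: 21 10β-acetoxy-11-hydroxy-4β-[3-methyl-1-(2,4,6-trimethoxyphenyl)butyl]-1βH-guai-5-en-3-one
Conditions: Co(acac)2 (cat.), PhSiH3, O2 (1 atm), i-PrOH–THF, rt
Reagents that add atoms: dioxygen, O=O
Why: Mukaiyama hydration (hydrogen-atom transfer, Markovnikov) converts the 1,1-disubstituted alkene into the tertiary alcohol, the hindered trisubstituted C5=C6 bond reacting much more slowly.

Step 13
Reactants: 21 10β-acetoxy-11-hydroxy-4β-[3-methyl-1-(2,4,6-trimethoxyphenyl)butyl]-1βH-guai-5-en-3-one
Product: 22 10β-acetoxy-4β-[3-methyl-1-(2,4,6-trimethoxyphenyl)butyl]-11-triethylsilyloxy-1βH-guai-5-en-3-one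
Conditions: Et3SiOTf, 2,6-lutidine, CH2Cl2, −78 to 0 °C
Reagents that add atoms: triethylsilyl trifluoromethanesulfonate, CC[Si](CC)(CC)OS(=O)(=O)C(F)(F)F
Why: Silyl triflate/lutidine silylation of the tertiary alcohol differentiates the C11 oxygen from the C10 oxygen that is unmasked in step 14.

Step 14
Reactants: 22 10β-acetoxy-4β-[3-methyl-1-(2,4,6-trimethoxyphenyl)butyl]-11-triethylsilyloxy-1βH-guai-5-en-3-one
Product: 23 4β-[3-methyl-1-(2,4,6-trimethoxyphenyl)butyl]-11-triethylsilyloxy-1βH-guai-5-ene-3β,10β-diol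
Conditions: LiAlH4, THF, 0 °C to rt
Reagents that add atoms: none
Why: Hydride reduction of the ketone (from the α face, anti to the C4 side chain; configuration irrelevant) and reductive cleavage of the tertiary acetate occur together.

Step 15
Reactants: 23 4β-[3-methyl-1-(2,4,6-trimethoxyphenyl)butyl]-11-triethylsilyloxy-1βH-guai-5-ene-3β,10β-diol
Product: 24 3β-O-(phenoxythiocarbonyl) derivative of 23
Conditions: PhOC(S)Cl, pyridine, DMAP, MeCN, 50 °C
Reagents that add atoms: O-phenyl chlorothionoformate, S=C(Cl)Oc1ccccc1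
Why: Acylation of the secondary alcohol sets up Barton–McCombie deoxygenation; the tertiary C10 hydroxyl and the silylated C11 oxygen do not react.

Step 16
Reactants: 24 3β-O-(phenoxythiocarbonyl) derivative of 23
Product: 25 4β-[3-methyl-1-(2,4,6-trimethoxyphenyl)butyl]-11-triethylsilyloxy-1βH-guai-5-en-10β-ol
Conditions: Bu3SnH, AIBN (cat.), toluene, 110 °C
Reagents that add atoms: none
Why: Barton–McCombie radical deoxygenation; the secondary C3 radical cannot rearrange through the neighbouring alkene (a bicyclo[2.1.0]pentane would be required) and is reduced by the stannane.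

Step 17
Reactants: 25 4β-[3-methyl-1-(2,4,6-trimethoxyphenyl)butyl]-11-triethylsilyloxy-1βH-guai-5-en-10β-ol
Product: 26 4β-[3-methyl-1-(2,4,6-trimethoxyphenyl)butyl]-11-triethylsilyloxy-1βH-guaia-5,10(14)-diene
Conditions: SOCl2, pyridine, CH2Cl2, −40 to 0 °C
Reagents that add atoms: none
Why: Dehydration through the chlorosulfite with pyridine (anti E2): H-1 is syn to the leaving group and cannot be lost, and removal of a methyl proton gives the exocyclic alkene.

Step 18
Reactants: 26 4β-[3-methyl-1-(2,4,6-trimethoxyphenyl)butyl]-11-triethylsilyloxy-1βH-guaia-5,10(14)-diene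
Product: 27 4β-[3-methyl-1-(2,4,6-trimethoxyphenyl)butyl]-11-triethylsilyloxy-1βH,10βH-guai-5-ene
Conditions: H2 (1 atm), RhCl(PPh3)3, benzene–EtOH, rt
Reagents that add atoms: none
Why: Homogeneous hydrogenation with RhCl(PPh3)3 reduces only the 1,1-disubstituted alkene; hydrogen should be delivered to the face of C10 that carries H-1, the other face being screened by the C2 methylene, which sets the C10 methyl α (trans to H-1).

Step 19
Reactants: 27 4β-[3-methyl-1-(2,4,6-trimethoxyphenyl)butyl]-11-triethylsilyloxy-1βH,10βH-guai-5-ene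
Product: 28 4β-[1-(3,5-dibromo-2,4,6-trimethoxyphenyl)-3-methylbutyl]-11-triethylsilyloxy-1βH,10βH-guai-5-ene
Conditions: NBS (2.1 equiv), MeCN, −20 to 0 °C
Reagents that add atoms: N-bromosuccinimide, O=C1CCC(=O)N1Br
Why: Electrophilic aromatic bromination of the highly activated ring at its two free positions is much faster than reaction at the shielded trisubstituted alkene.

Step 20
Reactants: 28 4β-[1-(3,5-dibromo-2,4,6-trimethoxyphenyl)-3-methylbutyl]-11-triethylsilyloxy-1βH,10βH-guai-5-ene
Product: 31 4β-[1-(3,5-diformyl-2,4,6-trimethoxyphenyl)-3-methylbutyl]-1βH,10βH-guai-5-en-11-ol, via dilithioarene 29 (not isolated), via silyl ether dialdehyde 30 (not isolated)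
Conditions: t-BuLi (4.4 equiv), THF, −78 °C; DMF, −78 to 0 °C; then 1 M HCl, THF, rt
Reagents that add atoms: N,N-dimethylformamide, CN(C)C=O
Why: Double bromine–lithium exchange, formylation of the aryllithium with DMF (Bouveault-type) and acidic hydrolysis, which also cleaves the triethylsilyl ether.

Step 21
Reactants: 31 4β-[1-(3,5-diformyl-2,4,6-trimethoxyphenyl)-3-methylbutyl]-1βH,10βH-guai-5-en-11-ol
Product: 32 CNP0281883.3
Conditions: EtSNa (excess), DMF, 120 °C; aq. HCl work-up
Reagents that add atoms: none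
Why: Nucleophilic (SN2) demethylation by thiolate, accelerated by the ortho/para formyl groups, frees the three phenols under basic conditions that spare the tertiary alcohol and the alkene.

**Compound list**

1 | (R)-(−)-carvone | CC1=CC[C@H](CC1=O)C(C)=C | starting material
2 | (2R,5R)-dihydrocarvone (C2 epimer tolerated) | C[C@@H]1CC[C@H](CC1=O)C(C)=C | intermediate
3 | ethyl vinyl ketone (pent-1-en-3-one) | CCC(=O)C=C | starting material
4 | (2R,5R)-2-methyl-2-(3-oxopentyl)-5-(prop-1-en-2-yl)cyclohexan-1-one (Michael adduct) | O=C1C[C@H](C(C)=C)CC[C@]1(C)CCC(=O)CC | intermediate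
5 | (7R,10R)-5-hydroxyeudesm-11-en-3-one (ketol, C4/C5 epimers) | CC1C2(O)C[C@H](C(C)=C)CC[C@]2(C)CCC1=O | intermediate
6 | 10-epi-α-cyperone, (7R,10R)-eudesma-4,11-dien-3-one | CC1=C2C[C@H](C(C)=C)CC[C@]2(C)CCC1=O | intermediate
7 | 3-acetoxy-10-epi-eudesma-3,5,11-triene | CC(=O)OC1=C(C)C2=C[C@H](C(C)=C)CC[C@]2(C)CC1 | intermediate
8 | 6α-hydroxy-10-epi-α-cyperone (OH cis to the C10 methyl) | CC1=C2[C@@H](O)[C@H](C(C)=C)CC[C@]2(C)CCC1=O | intermediate
9 | 6α-acetoxy-10-epi-α-cyperone | CC1=C2[C@@H](OC(C)=O)[C@H](C(C)=C)CC[C@]2(C)CCC1=O | intermediate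
10 | 6α-acetoxy-10-epi-1,2-dehydro-α-cyperone (6α-acetoxy-10-epi-eudesma-1,4,11-trien-3-one) | CC1=C2[C@@H](OC(C)=O)[C@H](C(C)=C)CC[C@]2(C)C=CC1=O | intermediate
11 | 1,5-bonded bicyclo[3.1.0]hexenone oxyallyl zwitterion | C[C+]1C([O-])=C[C@H]2[C@@]13[C@@H](OC(C)=O)[C@H](C(C)=C)CC[C@]23C | intermediate
12 | 6α,10β-diacetoxy-1βH-guaia-4,11-dien-3-one | CC1=C2[C@@H](OC(C)=O)[C@H](C(C)=C)CC[C@](C)(OC(C)=O)[C@H]2CC1=O | intermediate
13 | 2-hydroxy-4,6-dimethoxybenzaldehyde | O=Cc1c(O)cc(OC)cc1OC | starting material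
14 | tert-butyl 2-formyl-3,5-dimethoxyphenyl carbonate | O=Cc1c(OC(=O)OC(C)(C)C)cc(OC)cc1OC | intermediate
15 | isobutylmagnesium bromide | CC(C)C[Mg]Br | starting material
16 | tert-butyl 2-(1-hydroxy-3-methylbutyl)-3,5-dimethoxyphenyl carbonate (racemic) | CC(C)CC(O)c1c(OC(=O)OC(C)(C)C)cc(OC)cc1OC | intermediate
17 | diiodosamarium 10β-acetoxy-1βH-guaia-3,5,11-trien-3-olate | CC1=C(O[Sm](I)I)C[C@H]2C1=C[C@H](C(C)=C)CC[C@]2(C)OC(C)=O | intermediate
18 | (E)-3,5-dimethoxy-6-(3-methylbutylidene)cyclohexa-2,4-dien-1-one | CC(C)C/C=C1/C(=O)C=C(OC)C=C1OC | intermediate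
19 | 10β-acetoxy-4β-[1-(2-hydroxy-4,6-dimethoxyphenyl)-3-methylbutyl]-1βH-guaia-5,11-dien-3-one (C9′ as in the target) | CC(C)C[C@H](c1c(O)cc(OC)cc1OC)[C@@]1(C)C(=O)C[C@H]2C1=C[C@H](C(C)=C)CC[C@]2(C)OC(C)=O | intermediate
20 | 10β-acetoxy-4β-[3-methyl-1-(2,4,6-trimethoxyphenyl)butyl]-1βH-guaia-5,11-dien-3-one | CC(C)C[C@H](c1c(OC)cc(OC)cc1OC)[C@@]1(C)C(=O)C[C@H]2C1=C[C@H](C(C)=C)CC[C@]2(C)OC(C)=O | intermediate
21 | 10β-acetoxy-11-hydroxy-4β-[3-methyl-1-(2,4,6-trimethoxyphenyl)butyl]-1βH-guai-5-en-3-one | CC(C)C[C@H](c1c(OC)cc(OC)cc1OC)[C@@]1(C)C(=O)C[C@H]2C1=C[C@H](C(C)(C)O)CC[C@]2(C)OC(C)=O | intermediate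
22 | 10β-acetoxy-4β-[3-methyl-1-(2,4,6-trimethoxyphenyl)butyl]-11-triethylsilyloxy-1βH-guai-5-en-3-one | CC(C)C[C@H](c1c(OC)cc(OC)cc1OC)[C@@]1(C)C(=O)C[C@H]2C1=C[C@H](C(C)(C)O[Si](CC)(CC)CC)CC[C@]2(C)OC(C)=O | intermediate
23 | 4β-[3-methyl-1-(2,4,6-trimethoxyphenyl)butyl]-11-triethylsilyloxy-1βH-guai-5-ene-3β,10β-diol | CC(C)C[C@H](c1c(OC)cc(OC)cc1OC)[C@@]1(C)[C@@H](O)C[C@H]2C1=C[C@H](C(C)(C)O[Si](CC)(CC)CC)CC[C@]2(C)O | intermediate
24 | 3β-O-(phenoxythiocarbonyl) derivative of 23 | CC(C)C[C@H](c1c(OC)cc(OC)cc1OC)[C@@]1(C)[C@@H](OC(=S)Oc3ccccc3)C[C@H]2C1=C[C@H](C(C)(C)O[Si](CC)(CC)CC)CC[C@]2(C)O | intermediate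
25 | 4β-[3-methyl-1-(2,4,6-trimethoxyphenyl)butyl]-11-triethylsilyloxy-1βH-guai-5-en-10β-ol | CC(C)C[C@H](c1c(OC)cc(OC)cc1OC)[C@@]1(C)CC[C@H]2C1=C[C@H](C(C)(C)O[Si](CC)(CC)CC)CC[C@]2(C)O | intermediate
26 | 4β-[3-methyl-1-(2,4,6-trimethoxyphenyl)butyl]-11-triethylsilyloxy-1βH-guaia-5,10(14)-diene | CC(C)C[C@H](c1c(OC)cc(OC)cc1OC)[C@@]1(C)CC[C@H]2C1=C[C@H](C(C)(C)O[Si](CC)(CC)CC)CCC2=C | intermediate
27 | 4β-[3-methyl-1-(2,4,6-trimethoxyphenyl)butyl]-11-triethylsilyloxy-1βH,10βH-guai-5-ene | CC(C)C[C@H](c1c(OC)cc(OC)cc1OC)[C@@]1(C)CC[C@H]2C1=C[C@H](C(C)(C)O[Si](CC)(CC)CC)CC[C@H]2C | intermediate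
28 | 4β-[1-(3,5-dibromo-2,4,6-trimethoxyphenyl)-3-methylbutyl]-11-triethylsilyloxy-1βH,10βH-guai-5-ene | CC(C)C[C@H](c1c(OC)c(Br)c(OC)c(Br)c1OC)[C@@]1(C)CC[C@H]2C1=C[C@H](C(C)(C)O[Si](CC)(CC)CC)CC[C@H]2C | intermediate
29 | 3′,5′-dilithio analogue of 28 | CC(C)C[C@H](c1c(OC)c([Li])c(OC)c([Li])c1OC)[C@@]1(C)CC[C@H]2C1=C[C@H](C(C)(C)O[Si](CC)(CC)CC)CC[C@H]2C | intermediate
30 | 4β-[1-(3,5-diformyl-2,4,6-trimethoxyphenyl)-3-methylbutyl]-11-triethylsilyloxy-1βH,10βH-guai-5-ene | CC(C)C[C@H](c1c(OC)c(C=O)c(OC)c(C=O)c1OC)[C@@]1(C)CC[C@H]2C1=C[C@H](C(C)(C)O[Si](CC)(CC)CC)CC[C@H]2C | intermediate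
31 | 4β-[1-(3,5-diformyl-2,4,6-trimethoxyphenyl)-3-methylbutyl]-1βH,10βH-guai-5-en-11-ol | CC(C)C[C@H](c1c(OC)c(C=O)c(OC)c(C=O)c1OC)[C@@]1(C)CC[C@H]2C1=C[C@H](C(C)(C)O)CC[C@H]2C | intermediate
32 | CNP0281883.3, (1R,4R,7R,10R,9′S)-4-[1-(3,5-diformyl-2,4,6-trihydroxyphenyl)-3-methylbutyl]guai-5-en-11-ol | CC(C)C[C@H](c1c(O)c(C=O)c(O)c(C=O)c1O)[C@@]1(C)CC[C@H]2C1=C[C@H](C(C)(C)O)CC[C@H]2C | target

**Step count and risks**

Total step count: 21. Longest linear sequence: 19 steps (1–7 and 10–21); steps 8–9 build the aryl branch that joins in step 10.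

Steps most likely to fail:

1. Step 10 (proposed new method). The dienolate may be protonated before it meets the quinone methide, bond through C6 or through oxygen, or add with poor facial control at C4 or at the quinone methide (wrong configuration at C9′). The quinone methide may also oligomerise or be reduced by residual SmI2. The fallback uses known reactions only and changes the bond-forming mode: the aryl carbon enters as an aldehyde by aldol addition and the isobutyl chain by SN1 allylation. It sets out from 12. Mukaiyama hydration (Co(acac)2, PhSiH3, O2) gives the C11 alcohol F1, and Et3SiOTf/2,6-lutidine its triethylsilyl ether F2. SmI2 (2.0 equiv, THF, −78 °C) followed by 2,4,6-trimethoxybenzaldehyde gives, by the α-selective samarium Reformatsky-type aldol, the benzylic alcohol F3. BF3·OEt2 and (2-methylallyl)trimethylsilane at −78 °C replace the doubly ortho-oxygenated benzylic hydroxyl by SN1 allylation, the silane approaching from the side of C5/C6, away from the complexed C3 carbonyl, to give the methallyl compound F4. H2 with RhCl(PPh3)3 saturates its 1,1-disubstituted alkene, and the route is rejoined at 22.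

2. Step 18 (together with step 17). Elimination may run toward C9 instead of the methyl group, hydrogen may be delivered to the α face of C10, or the C5=C6 bond may migrate or be saturated. The fallback replaces elimination–hydrogenation by radical deoxygenation. It sets out from 25. Methyl chlorooxoacetate/DMAP gives the tertiary methyl oxalate F5. Bu3SnH/AIBN in refluxing toluene fragments it to the C10 radical, which should take a hydrogen atom from the stannane on the less hindered β face. The route is rejoined at 27.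

3. Step 15. Acylation of the neopentyl-type C3 alcohol beside the fully substituted C4 may stall, so that the deoxygenation cannot be started. The fallback deoxygenates through the enol triflate instead. It sets out from 22. KHMDS/PhNTf2 gives the enol triflate F6 (only C2 can be enolised). Pd(OAc)2/PPh3 with HCO2H/Et3N reduces it to the cyclopentene F7. LiAlH4 cleaves the C10 acetate to give the alcohol F8, and SOCl2/pyridine gives the triene F9. H2 with RhCl(PPh3)3 saturates the C2=C3 and C10=C14 bonds together, and the route is rejoined at 27.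

**Further compounds**

F1 | step 10 | 6α,10β-diacetoxy-11-hydroxy-1βH-guai-4-en-3-one | CC1=C2[C@@H](OC(C)=O)[C@H](C(C)(C)O)CC[C@](C)(OC(C)=O)[C@H]2CC1=O
F2 | step 10 | 6α,10β-diacetoxy-11-triethylsilyloxy-1βH-guai-4-en-3-one | CC1=C2[C@@H](OC(C)=O)[C@H](C(C)(C)O[Si](CC)(CC)CC)CC[C@](C)(OC(C)=O)[C@H]2CC1=O
F3 | step 10 | 10β-acetoxy-4β-[hydroxy(2,4,6-trimethoxyphenyl)methyl]-11-triethylsilyloxy-1βH-guai-5-en-3-one (carbinol epimers) | OC(c1c(OC)cc(OC)cc1OC)[C@@]1(C)C(=O)C[C@H]2C1=C[C@H](C(C)(C)O[Si](CC)(CC)CC)CC[C@]2(C)OC(C)=O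
F4 | step 10 | 10β-acetoxy-4β-[3-methyl-1-(2,4,6-trimethoxyphenyl)but-3-enyl]-11-triethylsilyloxy-1βH-guai-5-en-3-one | CC(=C)C[C@H](c1c(OC)cc(OC)cc1OC)[C@@]1(C)C(=O)C[C@H]2C1=C[C@H](C(C)(C)O[Si](CC)(CC)CC)CC[C@]2(C)OC(C)=O
F5 | step 18 | 10β-O-(methoxyoxalyl) derivative of 25 | CC(C)C[C@H](c1c(OC)cc(OC)cc1OC)[C@@]1(C)CC[C@H]2C1=C[C@H](C(C)(C)O[Si](CC)(CC)CC)CC[C@]2(C)OC(=O)C(=O)OC
F6 | step 15 | C2=C3 enol triflate of 22 | CC(C)C[C@H](c1c(OC)cc(OC)cc1OC)[C@@]1(C)C(OS(=O)(=O)C(F)(F)F)=C[C@H]2C1=C[C@H](C(C)(C)O[Si](CC)(CC)CC)CC[C@]2(C)OC(C)=O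
F7 | step 15 | 10β-acetoxy-4β-[3-methyl-1-(2,4,6-trimethoxyphenyl)butyl]-11-triethylsilyloxy-1βH-guaia-2,5-diene | CC(C)C[C@H](c1c(OC)cc(OC)cc1OC)[C@@]1(C)C=C[C@H]2C1=C[C@H](C(C)(C)O[Si](CC)(CC)CC)CC[C@]2(C)OC(C)=O
F8 | step 15 | 4β-[3-methyl-1-(2,4,6-trimethoxyphenyl)butyl]-11-triethylsilyloxy-1βH-guaia-2,5-dien-10β-ol | CC(C)C[C@H](c1c(OC)cc(OC)cc1OC)[C@@]1(C)C=C[C@H]2C1=C[C@H](C(C)(C)O[Si](CC)(CC)CC)CC[C@]2(C)O
F9 | step 15 | 4β-[3-methyl-1-(2,4,6-trimethoxyphenyl)butyl]-11-triethylsilyloxy-1βH-guaia-2,5,10(14)-triene | CC(C)C[C@H](c1c(OC)cc(OC)cc1OC)[C@@]1(C)C=C[C@H]2C1=C[C@H](C(C)(C)O[Si](CC)(CC)CC)CCC2=C
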